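**Retrosynthetic overview**
1. Target 14 ⇐ 11: one hydrogenation turns the aryl ketone into the benzylic CH2 and removes both O-benzyl groups.
2. 11 ⇐ 8 + 9: the C3–C(aryl carbonyl) bond comes from a carbene-catalysed cross-benzoin. The aldehyde carbon of 9 reacts as an aroyl anion equivalent (Breslow intermediate) with the C3 ketone of the keto tautomer of 8. Both stereocenters are set here, by dynamic kinetic resolution through the achiral enol.
3. 8 ⇐ 3 + formaldehyde: aldol, lactonization and decarboxylation. The lactone is the only ring formed, and it is made before the key step.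
4. 3 ⇐ 1 + 2: crossed Claisen condensation. Both aromatic rings come from the starting materials.

Assumption: the sense of induction of the triazolium catalyst in step 3 cannot be known in advance; both enantiomers of the salt are commercially available, and the first run establishes which one gives the (3R,4S) series.

**Route**

Step 1
Reactants: 1 ethyl 3-(3,4-dimethoxyphenyl)propanoate; 2 diethyl oxalate
Product: 3 diethyl 2-(3,4-dimethoxybenzyl)-3-oxobutanedioate (racemic keto–enol mixture)
Conditions: NaOEt (1.1 equiv), 2 (1.2 equiv), Et2O–EtOH, 0 °C to rt; then cold 1 M HCl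
Reagents that add atoms: none
Why: Crossed Claisen condensation; the non-enolizable, highly electrophilic oxalate acylates the ester enolate of 1, and formation of the stabilised enolate of 3 drives the equilibrium.

Step 2
Reactants: 3 diethyl 2-(3,4-dimethoxybenzyl)-3-oxobutanedioate; 4 formaldehyde (37% aqueous, 1.05 equiv)
Product: 8 4-(3,4-dimethoxybenzyl)-3-hydroxyfuran-2(5H)-one, via hydroxymethyl aldol adduct 5 (not isolated), via ester keto lactone 6 (not isolated), via keto lactone acid 7 (not isolated)
Conditions: K2CO3 (0.3 equiv), H2O–EtOH, 0 °C to rt; then 20% aq. H2SO4, 90 °C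
Reagents that add atoms: none
Why: Aldol hydroxymethylation of the β-keto ester enolate, lactonization of the new primary alcohol onto the activated oxalyl ester (five-membered ring; the other ester would give a four-membered ring), then acid hydrolysis and decarboxylation of the β-keto acid; the product is the achiral enol, so no stereocenter has to be controlled.

Step 3
Reactants: 8 4-(3,4-dimethoxybenzyl)-3-hydroxyfuran-2(5H)-one; 9 3,4-bis(benzyloxy)benzaldehyde (1.5 equiv)
Product: 11 (3R,4S)-3-[3,4-bis(benzyloxy)benzoyl]-4-(3,4-dimethoxybenzyl)-3-hydroxyoxolan-2-one, via keto tautomer 10 (not isolated)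
Conditions: cis-2-(pentafluorophenyl)-5a,10b-dihydro-4H,6H-indeno[2,1-b][1,2,4]triazolo[4,3-d][1,4]oxazin-2-ium tetrafluoroborate (15 mol %, enantiomer chosen for the (3R,4S) product), iPr2NEt (30 mol %), 4 Å MS, CH2Cl2–TBME, 0 °C to rt, Ar
Reagents that add atoms: none
Why: Proposed new method: a dynamic kinetic asymmetric cross-benzoin in which the triazolylidene carbene turns aldehyde 9 into its Breslow intermediate (an aroyl anion equivalent, so the normally electrophilic aldehyde carbon is the nucleophile) and this adds to the C3 ketone of keto tautomer 10; the achiral enol 8 (about as acidic as a phenol, so tolerated by the carbene and acting as proton shuttle) supplies both enantiomers of the keto form by fast proton transfer, the cis-locked vicinal dicarbonyl of 10 is more electrophilic than 9 so the reversible homo-benzoin of 9 drains into the cross adduct, attack comes anti to the C4 benzyl group (aroyl trans to benzyl, OH cis) and the chiral catalyst accepts only the (4S)-ketone, which sets C3 (R) and C4 (S) together; closest known reaction type: carbene-catalysed cross-benzoin of aldehydes with α-keto esters, including its dynamic kinetic version on racemising β-stereogenic α-keto esters.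

Step 4
Reactants: 11 (3R,4S)-3-[3,4-bis(benzyloxy)benzoyl]-4-(3,4-dimethoxybenzyl)-3-hydroxyoxolan-2-one
Product: 14 (3S,4S)-3-(3,4-dihydroxybenzyl)-4-(3,4-dimethoxybenzyl)-3-hydroxyoxolan-2-one, via catechol ketone 12 (not isolated), via benzylic carbinol 13 (not isolated)
Conditions: H2 (4 atm), 10% Pd/C, AcOH–EtOAc, HClO4 (5 mol %), 40 °C
Reagents that add atoms: none
Why: Catalytic hydrogenolysis, the standard way to take 7-oxo lignan lactones to the benzyl compounds: O-benzyl cleavage, ketone hydrogenation, then acid-assisted cleavage of the benzylic C–O bond helped by the para-hydroxyl; the tertiary C3–OH is not benzylic and stays, no bond at C3 or C4 is touched, and the C3 descriptor changes from R to S only because C=O becomes CH2.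

**Compound list**
1 | ethyl 3-(3,4-dimethoxyphenyl)propanoate | CCOC(=O)CCc1ccc(OC)c(OC)c1 | starting material
2 | diethyl oxalate | CCOC(=O)C(=O)OCC | starting material
3 | diethyl 2-(3,4-dimethoxybenzyl)-3-oxobutanedioate (racemic) | CCOC(=O)C(=O)C(Cc1ccc(OC)c(OC)c1)C(=O)OCC | intermediate
4 | formaldehyde | C=O | starting material
5 | diethyl 2-(3,4-dimethoxybenzyl)-2-(hydroxymethyl)-3-oxobutanedioate (racemic, not isolated) | CCOC(=O)C(=O)C(CO)(Cc1ccc(OC)c(OC)c1)C(=O)OCC | intermediate
6 | ethyl 3-(3,4-dimethoxybenzyl)-4,5-dioxooxolane-3-carboxylate (racemic, not isolated) | CCOC(=O)C1(Cc2ccc(OC)c(OC)c2)COC(=O)C1=O | intermediate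
7 | 3-(3,4-dimethoxybenzyl)-4,5-dioxooxolane-3-carboxylic acid (racemic, not isolated) | OC(=O)C1(Cc2ccc(OC)c(OC)c2)COC(=O)C1=O | intermediate
8 | 4-(3,4-dimethoxybenzyl)-3-hydroxyfuran-2(5H)-one (achiral enol) | COc1ccc(CC2=C(O)C(=O)OC2)cc1OC | intermediate
9 | 3,4-bis(benzyloxy)benzaldehyde | O=Cc1ccc(OCc2ccccc2)c(OCc2ccccc2)c1 | starting material
10 | (4S)-4-(3,4-dimethoxybenzyl)oxolane-2,3-dione (keto tautomer, not isolated) | COc1ccc(C[C@H]2COC(=O)C2=O)cc1OC | intermediate
11 | (3R,4S)-3-[3,4-bis(benzyloxy)benzoyl]-4-(3,4-dimethoxybenzyl)-3-hydroxyoxolan-2-one | COc1ccc(C[C@H]2COC(=O)[C@]2(O)C(=O)c2ccc(OCc3ccccc3)c(OCc3ccccc3)c2)cc1OC | intermediate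
12 | (3R,4S)-3-(3,4-dihydroxybenzoyl)-4-(3,4-dimethoxybenzyl)-3-hydroxyoxolan-2-one (not isolated) | COc1ccc(C[C@H]2COC(=O)[C@]2(O)C(=O)c2ccc(O)c(O)c2)cc1OC | intermediate
13 | (3R,4S)-3-[(3,4-dihydroxyphenyl)(hydroxy)methyl]-4-(3,4-dimethoxybenzyl)-3-hydroxyoxolan-2-one (both carbinol epimers, not isolated) | COc1ccc(C[C@H]2COC(=O)[C@]2(O)C(O)c2ccc(O)c(O)c2)cc1OC | intermediate
14 | (3S,4S)-3-(3,4-dihydroxybenzyl)-4-(3,4-dimethoxybenzyl)-3-hydroxyoxolan-2-one | COc1ccc(C[C@H]2COC(=O)[C@]2(O)Cc2ccc(O)c(O)c2)cc1OC | target

**Step count**
Total: 4 steps. Longest linear sequence: 4 steps (1 → 3 → 8 → 11 → 14); aldehyde 9 is bought.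

**Steps most likely to fail, with fallbacks**

Step 3 is the main risk. Lactone 8 rests as a stabilised enol, so only a small share is the electrophilic keto form, and the cross adduct could revert by retro-benzoin. The fallback sets out from 8 and comes back to the route at 14. Enol lactone 8 is reduced by dynamic kinetic asymmetric transfer hydrogenation (RuCl(p-cymene)[(S,S)-TsDPEN] or its mirror image, HCO2H–Et3N, DMF, rt; hydride adds to the keto tautomer anti to the benzyl group) to cis-(3S,4S)-4-(3,4-dimethoxybenzyl)-3-hydroxyoxolan-2-one F1. Its dianion (LiHMDS 2.2 equiv, THF–DMPU, −78 °C) is C-alkylated with commercial 3,4-bis(benzyloxy)benzyl bromide anti to the C4 substituent to give (3S,4S)-3-[3,4-bis(benzyloxy)benzyl]-4-(3,4-dimethoxybenzyl)-3-hydroxyoxolan-2-one F2. H2, Pd/C, EtOAc, rt then removes the two benzyl groups and gives 14.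

Step 4 is the second risk. Under acid on palladium the carbinol next to the tertiary alcohol could rearrange (pinacol type), or the electron-rich ketone could stop at the carbinol. The fallback sets out from 11 and comes back at 14. H2 (1 atm), Pd/C, EtOAc, rt without acid removes only the O-benzyl groups, and catechol ketone 12 is isolated (any 13 formed is carried along). Et3SiH (4 equiv), TFA, CH2Cl2, 0 °C to rt then reduces the aryl ketone to CH2 by ionic hydrogenation, two hydride transfers to para-hydroxy-stabilised benzylic cations, to give 14. This way makes no compound outside the list, none F0.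

Step 2 is the third risk. Formaldehyde can add a second time at C4 of 8 or attack the electron-rich arene during the hot acid stage. The fallback sets out from 3 and comes back at 8. Diester 3 is first hydrolysed and decarboxylated (10% aq. H2SO4, reflux) to 4-(3,4-dimethoxyphenyl)-2-oxobutanoic acid F3. Aqueous formaldehyde, K2CO3, H2O, rt, followed by acidification, then gives aldol hydroxymethylation at C3 and lactonization to 8.

**Further compounds**
F1 | step 3 | (3S,4S)-4-(3,4-dimethoxybenzyl)-3-hydroxyoxolan-2-one | COc1ccc(C[C@H]2COC(=O)[C@H]2O)cc1OC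
F2 | step 3 | (3S,4S)-3-[3,4-bis(benzyloxy)benzyl]-4-(3,4-dimethoxybenzyl)-3-hydroxyoxolan-2-one | COc1ccc(C[C@H]2COC(=O)[C@]2(O)Cc2ccc(OCc3ccccc3)c(OCc3ccccc3)c2)cc1OC
F0 | step 4 | none | none
F3 | step 2 | 4-(3,4-dimethoxyphenyl)-2-oxobutanoic acid | COc1ccc(CCC(=O)C(=O)O)cc1OC
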